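Cuts, late to early: the C8–O acyl bond (tiglate), C11=C13 and the C3 carbonyl (back to a PMB ether). Then C4 is rejoined to C8. Behind that: C6–O (lactone), C1=C2, C10–C14, C10–C1, C8–C9, C7–C11 and C3–C4.
Enabling feature: in the ten-membered ring C1–C10, the Z alkene C4=C5 (C3 and C6 on the same side) faces oxygen-bearing C8 across the ring. A C4–C8 bond divides this ring into the cyclopentane C4–C5–C6–C7–C8, which carries the cis γ-lactone at C6–C7, and the cycloheptene C8–C9–C10–C1–C2–C3–C4, which holds the cis C1=C2 and the C10 carbinol. A C4=C5 alkene and a C8 ketone are exactly what a C8 hydroxy C5 sulfonate leaves when C4–C8 breaks.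
Forward ring order: cyclopentane (from the dione), temporary bridged δ-lactone (C5–O to C8), cycloheptene by metathesis, γ-lactone, then the ten-membered ring by fragmentation.
Stereochemistry: C3 from Pd with a chiral ligand (erased at the end); C4 and C5 from a CBS desymmetrisation; C7 from enolate alkylation anti to the C3 chain; C8 (ring fusion) from the C5–O tether; C10 from chelation; C6 from an SN2 lactonisation; C5 again from C8–OH-directed hydride; the final C8 from C10–OH-directed hydride.
The ring fusion must be cis (C15 and O8 on one face). Only then can C3 sit axial on the cyclopentane while the C5 sulfonate, cis to C3, is antiperiplanar to C4–C8, which is what gives the Z alkene.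
Key step: step 18

Convention: germacrane numbering of 36 is used for all intermediates (ring C1–C10, lactone C11–C13, C14 on C10, C15 on C4). With the cyclopentane drawn C4→C5→C6→C7→C8 clockwise, β points toward the viewer and α away.
Assumption: the ligand enantiomer in step 3 is chosen to give the (3R) ether. C3 ends as a carbonyl carbon, so the configuration that the ligand sets does not carry through to the target.
Assumption: 36 is made as the open γ-hydroxy dienone that is drawn. Reversible closure of C10–OH onto C3=O across the Z alkene would be a property of the product itself.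

Step 1
Reactants: 1 4-methoxybenzyl alcohol; 2 propargyl bromide
Product: 3 4-methoxybenzyl propargyl ether
Conditions: NaH, Bu4NI (cat.), THF, 0 °C → rt
Reagents that add atoms: none
Why: Williamson ether synthesis of a primary alkoxide with a reactive propargylic bromide.

Step 2
Reactants: 3 4-methoxybenzyl propargyl ether
Product: 4 4-methoxybenzyloxyallene
Conditions: KOtBu (0.3 equiv), THF, rt
Reagents that add atoms: none
Why: Base-catalysed propargyl–allene isomerisation, which for propargyl ethers stops at the alkoxyallene.

Step 3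
Reactants: 4 4-methoxybenzyloxyallene; 5 2-methylcyclopentane-1,3-dione
Product: 6 (R)-2-[1-(4-methoxybenzyloxy)prop-2-en-1-yl]-2-methylcyclopentane-1,3-dione
Conditions: Pd2(dba)3·CHCl3 (2.5 mol %), DACH-phenyl Trost ligand (7.5 mol %; single enantiomer, chosen for the drawn configuration), PhCO2H (10 mol %), CH2Cl2, rt
Reagents that add atoms: none
Why: Palladium-catalysed hydroalkylation of an alkoxyallene (an asymmetric allylic alkylation in which hydropalladation gives a 1-alkoxy-π-allyl complex): the acidic 2-alkyl-1,3-dione attacks the oxygen-bearing terminus to give the branched allylic ether, reversible O-alkylation drains to the C-alkylated product, and the chiral ligand sets C3 while C4 is still prochiral.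

Step 4
Reactants: 6 (R)-2-[1-(4-methoxybenzyloxy)prop-2-en-1-yl]-2-methylcyclopentane-1,3-dione
Product: 7 (2R,3S)-3-hydroxy-2-[(1R)-1-(4-methoxybenzyloxy)prop-2-en-1-yl]-2-methylcyclopentan-1-one (5β-OH cis to the β C3 chain, C15 α)
Conditions: (R)-2-methyl-CBS-oxazaborolidine (20 mol %), catecholborane (1.2 equiv), toluene, −78 → −40 °C; MeOH
Reagents that add atoms: none
Why: Corey–Bakshi–Shibata reduction run as a desymmetrisation of a 2,2-disubstituted cyclopentane-1,3-dione: the catalyst dictates an (S) carbinol (quaternary C4 as the large flank, CH2 as the small one) and hydride enters from the face of the small methyl group, so only one of the two carbonyl groups satisfies both demands, which fixes C4 and places the C5 hydroxyl cis to the C3 chain, while catecholborane leaves the vinyl group untouched.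

Step 5
Reactants: 7 ketol
Product: 8 5β-triethylsilyl ether of 7
Conditions: Et3SiCl, imidazole, CH2Cl2, 0 °C
Reagents that add atoms: chlorotriethylsilane, CC[Si](Cl)(CC)CC
Why: Standard silylation of a secondary alcohol, which prevents alkoxide formation (and retro-aldol cleavage) in the enolate step.

Step 6
Reactants: 8 5β-triethylsilyl ether; 9 2-bromo-N,N-dimethylacetamide
Product: 11 7α-(dimethylcarbamoylmethyl) ketol (5β-OH free), via triethylsilyl ether 10 (not isolated)
Conditions: LiN(iPr)2 (1.1 equiv), THF, −78 °C; 9, DMPU, −78 → −30 °C; then 1 M HCl, THF, 0 °C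
Reagents that add atoms: none
Why: Kinetic enolate alkylation: the ketone can enolise only toward C7 because C4 is quaternary, the bromoacetamide approaches the enolate anti to the β C3 chain and the β silyloxy group so that C11 is α, dilute acid then removes the silyl ether in the same flask, and the tertiary amide is chosen because it resists the later Grignard reagents and the C8 alkoxide.

Step 7
Reactants: 11 7α-(dimethylcarbamoylmethyl) ketol; 12 bromoacetyl bromide
Product: 13 5β-bromoacetate of 11
Conditions: pyridine, CH2Cl2, −20 → 0 °C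
Reagents that add atoms: none
Why: Acylation of the only hydroxyl group with a reactive acyl bromide, which places C9 and C10 on the β oxygen at C5.

Step 8
Reactants: 13 5β-bromoacetate
Product: 14 bridged hydroxy δ-lactone (O5–C10(=O)–C9H2–C8 bridge on the β face, a 2-oxabicyclo[3.2.1]octan-3-one; 8α-OH)
Conditions: SmI2 (2.2 equiv), THF, −78 °C
Reagents that add atoms: none
Why: SmI2-promoted intramolecular Reformatsky reaction of a β-bromoacetoxy ketone: the samarium enolate hangs from the β oxygen at C5 and can reach the C8 carbonyl only from the β face through a chelated six-membered transition state, which is also the face anti to the C7 side chain, so C9 ends cis to the C3 chain and O8 cis to C15, the relation that becomes the cis ring fusion.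

Step 9
Reactants: 14 bridged hydroxy δ-lactone
Product: 16 vinyl ketone diol (C8–C9H2–C10(=O)–C1H=CH2; 5β-OH; 8α-OH), via Weinreb amide 15 (not isolated)
Conditions: MeNH(OMe)·HCl, iPrMgCl, THF, −20 °C; then CH2=CHMgBr, −78 → 0 °C; inverse quench into cold 1 M HCl
Reagents that add atoms: N,O-dimethylhydroxylamine hydrochloride, CNOC.Cl; vinylmagnesium bromide, C=C[Mg]Br
Why: One-pot Weinreb ketone synthesis: the magnesium amide opens the δ-lactone, the chelated tetrahedral adduct of the N-methoxy amide stops the vinyl Grignard reagent at the ketone stage, the less electrophilic dimethylamide is spared at low temperature, and the cold acidic quench keeps the freed amine from adding to the enone.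

Step 10
Reactants: 16 vinyl ketone diol
Product: 17 (10R)-divinyl triol (C10 bears CH3, OH and vinyl)
Conditions: MeMgBr (4 equiv), CH2Cl2–Et2O, −78 °C
Reagents that add atoms: methylmagnesium bromide, C[Mg]Br
Why: Chelation-controlled 1,2-addition of a Grignard reagent to a β-hydroxy ketone: magnesium bridges the C8 alkoxide and the C10 carbonyl in a six-membered ring that keeps the quaternary C4 equatorial and C7 axial, and methyl attacks the carbonyl face anti to C7, which gives the (10R) carbinol.

Step 11
Reactants: 17 (10R)-divinyl triol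
Product: 18 cis-fused hydroazulene triol (C4–C8 fusion; C15 α, 8-OH α, 5-OH β, 7-CH2CONMe2 α, (3R)-OPMB, (10R)-OH, cis C1=C2)
Conditions: second-generation Hoveyda–Grubbs catalyst (5 mol %), toluene (2 mM), 80 °C
Reagents that add atoms: none
Why: Ring-closing metathesis of two monosubstituted alkenes held cis on adjacent ring atoms closes the seven-membered ring, in which the new C1=C2 can only be cis, while the free allylic hydroxyl at C10 assists such closures and ethene escapes.

Step 12
Reactants: 18 cis-fused hydroazulene triol
Product: 19 C5 ketone diol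
Conditions: Dess–Martin periodinane, NaHCO3, CH2Cl2, 0 °C → rt
Reagents that add atoms: none
Why: Dess–Martin oxidation touches the only secondary alcohol, and its neutral buffered medium spares the β-hydroxy ketone from retro-aldol cleavage.

Step 13
Reactants: 19 C5 ketone diol
Product: 20 C10 triethylsilyl ether (8α-OH free)
Conditions: Et3SiOTf (1.1 equiv), 2,6-lutidine, CH2Cl2, −78 °C
Reagents that add atoms: triethylsilyl trifluoromethanesulfonate, CC[Si](CC)(CC)OS(=O)(=O)C(F)(F)F
Why: Selective silylation of the less hindered of two tertiary alcohols (C8–OH is flanked by the quaternary C4 and by C7), which installs the group that will block retro-aldol opening of the β-oxy ketone formed in the fragmentation.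

Step 14
Reactants: 20 C10 triethylsilyl ether
Product: 22 6β-bromo ketone (8-O-trimethylsilyl ether), via silyl enol ether 21 (not isolated)
Conditions: Me3SiOTf (2.2 equiv), Et3N, CH2Cl2, 0 °C; then NBS, THF, −78 °C
Reagents that add atoms: trimethylsilyl trifluoromethanesulfonate, C[Si](C)(C)OS(=O)(=O)C(F)(F)F; N-bromosuccinimide, O=C1CCC(=O)N1Br
Why: Soft enolisation followed by bromination of the silyl enol ether: the ketone can enolise only toward C6, no alkoxide is formed so the aldol unit survives, O8 is masked at the same time, and bromine enters anti to the α side chain at C7.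

Step 15
Reactants: 22 6β-bromo ketone
Product: 24 keto γ-lactone (cis-fused at C6–C7 on the α face; 8α-OH free), via iminium lactone bromide 23 (not isolated)
Conditions: MeCN–pH 5 acetate buffer, 45 °C
Reagents that add atoms: water, O
Why: Neighbouring-group lactonisation of a γ-halo amide (the ring closure known from halolactonisation of unsaturated amides): the amide oxygen displaces the activated α-keto bromide in a 5-exo-tet SN2 step with inversion, so O6 is α and cis to C11 as a five–five fusion demands, a wrongly placed bromide can epimerise through the enol, water turns the iminium ion into the lactone, and the mild acid also frees O8.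

Step 16
Reactants: 24 keto γ-lactone
Product: 25 5β-alcohol
Conditions: Me4NBH(OAc)3, MeCN–AcOH, −20 °C
Reagents that add atoms: none
Why: Hydroxyl-directed reduction of a β-hydroxy ketone with triacetoxyborohydride (Evans–Saksena type): boron binds the α C8 hydroxyl and delivers hydride to the α face of C5 through a six-membered transition state, so the new hydroxyl is β, trans to C15 and O6 and cis to C3, while the lactone is not reduced.

Step 17
Reactants: 25 5β-alcohol
Product: 26 lactone-fused cis-hydroazulenol 5β-mesylate (C15 α, 8-OH α, C3 and C9 β, O6 and C11 α, (3R)-OPMB, (10R)-OSiEt3)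
Conditions: MsCl, Et3N, CH2Cl2, −20 °C
Reagents that add atoms: methanesulfonyl chloride, CS(=O)(=O)Cl
Why: Sulfonylation through sulfene reaches the hindered secondary alcohol but not the tertiary C8 hydroxyl, and triethylamine is too weak a base to start the fragmentation.

Step 18
Reactants: 26 lactone-fused cis-hydroazulenol 5β-mesylate
Product: 27 (1Z,4Z,3R,6S,7S,10R) ten-membered C8 ketone with cis γ-lactone, C3–OPMB and C10–OSiEt3
Conditions: KN(SiMe3)2 (1.05 equiv), THF, −78 → −40 °C; AcOH, −78 °C
Reagents that add atoms: none
Why: The base removes the C8–OH proton and the alkoxide fragments in one concerted event, its lone pair forming C8=O while the C4–C8 σ bond becomes the C4=C5 π bond and mesylate leaves C5; this is the Grob fragmentation of a bicyclic 1,3-hydroxy sulfonate in its Wharton form, known to turn hydrindane and decalin diol monosulfonates into cyclononenones and cyclodecenones. No ring is closed by bond formation: the ten-membered ring emerges because the bond common to the five- and seven-membered rings is cut. No stereocentre is created, since C4, C5 and C8 become trigonal and C3, C6, C7 and C10 are not touched. The alkene geometry is set by the substrate: the cis fusion lets the cyclopentane adopt the half-chair with C3 axial and the β mesylate equatorial, so C5–O lies close to antiperiplanar to C4–C8 and C3 is gauche to C6, a relation that closes to cis (Z), whereas a trans-fused isomer would hold C3 equatorial and could only give the E alkene. The step needs fragmentation to outrun attack of the alkoxide on the lactone carbonyl and later loss of the lactone carboxylate from the ketone enolate; the first would pass through a strained 2,6-dioxabicyclo[2.2.1]heptane-type adduct, the second has the C6–O bond held near the nodal plane of a C7–C8 enolate by the five-membered lactone, and one equivalent of base, low temperature and an acid quench leave no base behind because potassium mesylate is not basic.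

Step 19
Reactants: 27 ten-membered keto lactone
Product: 28 (3R,6S,7S,10R) C10 hydroxy ketone
Conditions: HF·pyridine, pyridine, THF, 0 °C
Reagents that add atoms: none
Why: Buffered fluoride desilylation removes the triethylsilyl ether without the base that would open the β-hydroxy ketone by retro-aldol reaction and without the strong acid that would ionise the tertiary allylic alcohol.

Step 20
Reactants: 28 C10 hydroxy ketone
Product: 29 (3R,6S,7R,8R,10R) 8,10-anti diol
Conditions: Me4NBH(OAc)3, MeCN–AcOH, −30 °C
Reagents that add atoms: none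
Why: Second hydroxyl-directed triacetoxyborohydride reduction (Evans–Saksena type): boron bound to the C10 hydroxyl delivers hydride across a chair-like six-membered transition state to give the 8,10-anti diol, which is the (8R) alcohol, and lactone, alkenes and PMB ether are inert.

Step 21
Reactants: 29 8,10-anti diol; 30 tigloyl chloride
Product: 31 C8 tiglate (C10–OH free)
Conditions: Et3N, DMAP, CH2Cl2, 0 °C → rt
Reagents that add atoms: none
Why: DMAP-catalysed acylation esterifies the secondary C8 hydroxyl with retention and leaves the tertiary C10 hydroxyl alone, and the E ester cannot isomerise to anything more stable.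

Step 22
Reactants: 31 C8 tiglate
Product: 34 α-methylene lactone tiglate (C3–OPMB), via Mannich base 32 (not isolated), via methiodide 33 (not isolated)
Conditions: LiN(iPr)2 (2.2 equiv), THF, −78 °C; CH2=NMe2+ I−, −78 °C → rt; MeI, CH2Cl2, rt; aq NaHCO3
Reagents that add atoms: Eschenmoser's salt (N,N-dimethylmethyleneiminium iodide), C=[N+](C)C.[I-]; iodomethane, CI
Why: Kinetic lactone enolate formation followed by Mannich reaction with Eschenmoser's salt, quaternisation and β-elimination (the standard α-methylenation of γ-lactones): the first equivalent of base is taken by the C10 hydroxyl, the lactone CH2 is the most acidic C–H left because the tiglate has no α-hydrogen and its γ-methyl group is trans to the carbonyl, and the C11 stereocentre formed on the way is erased in the elimination.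

Step 23
Reactants: 34 α-methylene lactone tiglate
Product: 35 (3R) bis-allylic alcohol
Conditions: DDQ, CH2Cl2–pH 7 buffer, 0 °C
Reagents that add atoms: none
Why: Oxidative cleavage of a 4-methoxybenzyl ether by hydride abstraction and hydrolysis, which is neutral and tolerates the methylene lactone, the tiglate and the tertiary alcohol, and any onward oxidation at C3 only anticipates the last step.

Step 24
Reactants: 35 (3R) bis-allylic alcohol
Product: 36 target CNP0135074.2, (1Z,4Z,6S,7R,8R,10R)
Conditions: MnO2, CH2Cl2, rt
Reagents that add atoms: none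
Why: MnO2 oxidation is selective for allylic alcohols, so the doubly allylic C3 carbinol becomes the cross-conjugated dienone, which removes the auxiliary C3 stereocentre, while the tertiary alcohol and both esters are unaffected.

Compound list
1 | 4-methoxybenzyl alcohol | COc1ccc(CO)cc1 | starting material
2 | propargyl bromide | C#CCBr | starting material
3 | 4-methoxybenzyl propargyl ether | C#CCOCc1ccc(OC)cc1 | intermediate
4 | 4-methoxybenzyloxyallene | C=C=COCc1ccc(OC)cc1 | intermediate
5 | 2-methylcyclopentane-1,3-dione | CC1C(=O)CCC1=O | starting material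
6 | (R)-2-[1-(4-methoxybenzyloxy)prop-2-en-1-yl]-2-methylcyclopentane-1,3-dione | C=C[C@@H](OCc1ccc(OC)cc1)C2(C)C(=O)CCC2=O | intermediate
7 | (2R,3S)-3-hydroxy-2-[(1R)-1-(4-methoxybenzyloxy)prop-2-en-1-yl]-2-methylcyclopentan-1-one | C=C[C@@H](OCc1ccc(OC)cc1)[C@@]2(C)[C@@H](O)CCC2=O | intermediate
8 | 5β-triethylsilyl ether of 7 | C=C[C@@H](OCc1ccc(OC)cc1)[C@@]2(C)[C@@H](O[Si](CC)(CC)CC)CCC2=O | intermediate
9 | 2-bromo-N,N-dimethylacetamide | CN(C)C(=O)CBr | starting material
10 | 7α-(dimethylcarbamoylmethyl) 5β-triethylsilyl ether | C=C[C@@H](OCc1ccc(OC)cc1)[C@@]2(C)[C@@H](O[Si](CC)(CC)CC)C[C@H](CC(=O)N(C)C)C2=O | intermediate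
11 | 7α-(dimethylcarbamoylmethyl) ketol | C=C[C@@H](OCc1ccc(OC)cc1)[C@@]2(C)[C@@H](O)C[C@H](CC(=O)N(C)C)C2=O | intermediate
12 | bromoacetyl bromide | BrCC(=O)Br | starting material
13 | 5β-bromoacetate of 11 | C=C[C@@H](OCc1ccc(OC)cc1)[C@@]2(C)[C@@H](OC(=O)CBr)C[C@H](CC(=O)N(C)C)C2=O | intermediate
14 | bridged hydroxy δ-lactone | C=C[C@@H](OCc1ccc(OC)cc1)[C@@]2(C)[C@@H]3C[C@H](CC(=O)N(C)C)[C@@]2(O)CC(=O)O3 | intermediate
15 | Weinreb amide diol | C=C[C@@H](OCc1ccc(OC)cc1)[C@@]2(C)[C@@H](O)C[C@H](CC(=O)N(C)C)[C@@]2(O)CC(=O)N(C)OC | intermediate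
16 | vinyl ketone diol | C=C[C@@H](OCc1ccc(OC)cc1)[C@@]2(C)[C@@H](O)C[C@H](CC(=O)N(C)C)[C@@]2(O)CC(=O)C=C | intermediate
17 | (10R)-divinyl triol | C=C[C@@H](OCc1ccc(OC)cc1)[C@@]2(C)[C@@H](O)C[C@H](CC(=O)N(C)C)[C@@]2(O)C[C@@](C)(O)C=C | intermediate
18 | cis-fused hydroazulene triol | CN(C)C(=O)C[C@H]1C[C@H](O)[C@]2(C)[C@H](OCc3ccc(OC)cc3)C=C[C@](C)(O)C[C@]12O | intermediate
19 | C5 ketone diol | CN(C)C(=O)C[C@H]1CC(=O)[C@]2(C)[C@H](OCc3ccc(OC)cc3)C=C[C@](C)(O)C[C@]12O | intermediate
20 | C10 triethylsilyl ether | CN(C)C(=O)C[C@H]1CC(=O)[C@]2(C)[C@H](OCc3ccc(OC)cc3)C=C[C@](C)(O[Si](CC)(CC)CC)C[C@]12O | intermediate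
21 | C5 trimethylsilyl enol ether, 8-O-trimethylsilyl ether | CN(C)C(=O)C[C@H]1C=C(O[Si](C)(C)C)[C@]2(C)[C@H](OCc3ccc(OC)cc3)C=C[C@](C)(O[Si](CC)(CC)CC)C[C@]12O[Si](C)(C)C | intermediate
22 | 6β-bromo ketone, 8-O-trimethylsilyl ether | CN(C)C(=O)C[C@H]1[C@H](Br)C(=O)[C@]2(C)[C@H](OCc3ccc(OC)cc3)C=C[C@](C)(O[Si](CC)(CC)CC)C[C@]12O[Si](C)(C)C | intermediate
23 | iminium lactone bromide | C[N+](C)=C1O[C@H]2C(=O)[C@]3(C)[C@H](OCc4ccc(OC)cc4)C=C[C@](C)(O[Si](CC)(CC)CC)C[C@]3(O[Si](C)(C)C)[C@H]2C1.[Br-] | intermediate
24 | keto γ-lactone | O=C1O[C@H]2C(=O)[C@]3(C)[C@H](OCc4ccc(OC)cc4)C=C[C@](C)(O[Si](CC)(CC)CC)C[C@]3(O)[C@H]2C1 | intermediate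
25 | 5β-alcohol | O=C1O[C@H]2[C@H](O)[C@]3(C)[C@H](OCc4ccc(OC)cc4)C=C[C@](C)(O[Si](CC)(CC)CC)C[C@]3(O)[C@H]2C1 | intermediate
26 | lactone-fused cis-hydroazulenol 5β-mesylate | O=C1O[C@H]2[C@H](OS(C)(=O)=O)[C@]3(C)[C@H](OCc4ccc(OC)cc4)C=C[C@](C)(O[Si](CC)(CC)CC)C[C@]3(O)[C@H]2C1 | intermediate
27 | ten-membered C8 ketone with cis lactone, C3–OPMB, C10–OSiEt3 | O=C1O[C@H]2/C=C(/C)[C@H](OCc3ccc(OC)cc3)/C=C\[C@](C)(O[Si](CC)(CC)CC)CC(=O)[C@H]2C1 | intermediate
28 | C10 hydroxy ketone | O=C1O[C@H]2/C=C(/C)[C@H](OCc3ccc(OC)cc3)/C=C\[C@](C)(O)CC(=O)[C@H]2C1 | intermediate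
29 | (8R) 8,10-anti diol | O=C1O[C@H]2/C=C(/C)[C@H](OCc3ccc(OC)cc3)/C=C\[C@](C)(O)C[C@@H](O)[C@H]2C1 | intermediate
30 | tigloyl chloride | C/C=C(\C)C(=O)Cl | starting material
31 | C8 tiglate | O=C1O[C@H]2/C=C(/C)[C@H](OCc3ccc(OC)cc3)/C=C\[C@](C)(O)C[C@@H](OC(=O)/C(C)=C/C)[C@H]2C1 | intermediate
32 | Mannich base (C11 configuration immaterial) | CN(C)CC1C(=O)O[C@H]2/C=C(/C)[C@H](OCc3ccc(OC)cc3)/C=C\[C@](C)(O)C[C@@H](OC(=O)/C(C)=C/C)[C@@H]12 | intermediate
33 | methiodide of 32 | C[N+](C)(C)CC1C(=O)O[C@H]2/C=C(/C)[C@H](OCc3ccc(OC)cc3)/C=C\[C@](C)(O)C[C@@H](OC(=O)/C(C)=C/C)[C@@H]12.[I-] | intermediate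
34 | α-methylene lactone tiglate, C3–OPMB | C=C1C(=O)O[C@H]2/C=C(/C)[C@H](OCc3ccc(OC)cc3)/C=C\[C@](C)(O)C[C@@H](OC(=O)/C(C)=C/C)[C@@H]12 | intermediate
35 | (3R) bis-allylic alcohol | C=C1C(=O)O[C@H]2/C=C(/C)[C@H](O)/C=C\[C@](C)(O)C[C@@H](OC(=O)/C(C)=C/C)[C@@H]12 | intermediate
36 | CNP0135074.2 | C=C1C(=O)O[C@H]2/C=C(/C)C(=O)/C=C\[C@](C)(O)C[C@@H](OC(=O)/C(C)=C/C)[C@@H]12 | target

Total step count: 24
Longest linear sequence: 24 steps (1 to 36); 22 steps counted from 5.

Steps most likely to fail

Step 18. Acyl transfer from O6 to the cis C8 alkoxide (followed by epoxide closure onto C5), or enolisation of the new ketone with loss of the lactone carboxylate, may compete with fragmentation. The fallback lowers the oxidation level of C12 and sets out from 26. iBu2AlH (toluene, −78 °C) should give the lactol mesylate F1. Et3SiCl with imidazole should give the lactol triethylsilyl ether F2, which has no acyl group to migrate and a much poorer leaving group at C6. KN(SiMe3)2 should then give the ten-membered keto acetal F3, and HF·pyridine should remove both silyl groups to give the keto lactol F4. Ag2CO3 on Celite (Fétizon oxidation) restores the lactone, and the route is rejoined at 28.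

Step 20. Facial selectivity of the internal hydride delivery may be poor, because the methyl group and C1 on C10 are similar in size and the medium ring may override the chair transition state. The fallback sets out from 28 and aims at the other epimer on purpose. A Narasaka–Prasad reduction (Et2BOMe, NaBH4, THF–MeOH, −78 °C; external hydride on the boron chelate) should give the (8S) 8,10-syn diol F5. A Mitsunobu esterification with tiglic acid (PPh3, DIAD, toluene) then inverts C8 while forming the ester, and the route is rejoined at 31.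

Step 22. Deprotonation of the tiglate γ-position or of the doubly allylic C3–H, acyl shift to the C10 alkoxide, or conjugate addition of the amide base may compete with lactone enolisation. The fallback installs the methylene group before the ester and sets out from 29. Et3SiOTf with 2,6-lutidine should give the bis(triethylsilyl) ether F6. LiN(iPr)2 and Eschenmoser's salt should give the Mannich base F7, MeI the methiodide F8, and aqueous NaHCO3 the silylated α-methylene lactone F9. HF·pyridine frees the α-methylene lactone diol F10, and tigloyl chloride 30 with DMAP acylates only the secondary C8 hydroxyl, so the route is rejoined at 34.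

Further compounds
F1 | step 18 | lactol mesylate | OC1O[C@H]2[C@H](OS(C)(=O)=O)[C@]3(C)[C@H](OCc4ccc(OC)cc4)C=C[C@](C)(O[Si](CC)(CC)CC)C[C@]3(O)[C@H]2C1
F2 | step 18 | lactol triethylsilyl ether | CC[Si](CC)(CC)OC1O[C@H]2[C@H](OS(C)(=O)=O)[C@]3(C)[C@H](OCc4ccc(OC)cc4)C=C[C@](C)(O[Si](CC)(CC)CC)C[C@]3(O)[C@H]2C1
F3 | step 18 | ten-membered keto acetal | CC[Si](CC)(CC)OC1O[C@H]2/C=C(/C)[C@H](OCc3ccc(OC)cc3)/C=C\[C@](C)(O[Si](CC)(CC)CC)CC(=O)[C@H]2C1
F4 | step 18 | keto lactol | OC1O[C@H]2/C=C(/C)[C@H](OCc3ccc(OC)cc3)/C=C\[C@](C)(O)CC(=O)[C@H]2C1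
F5 | step 20 | (8S) 8,10-syn diol | O=C1O[C@H]2/C=C(/C)[C@H](OCc3ccc(OC)cc3)/C=C\[C@](C)(O)C[C@H](O)[C@H]2C1
F6 | step 22 | bis(triethylsilyl) ether | O=C1O[C@H]2/C=C(/C)[C@H](OCc3ccc(OC)cc3)/C=C\[C@](C)(O[Si](CC)(CC)CC)C[C@@H](O[Si](CC)(CC)CC)[C@H]2C1
F7 | step 22 | Mannich base | CN(C)CC1C(=O)O[C@H]2/C=C(/C)[C@H](OCc3ccc(OC)cc3)/C=C\[C@](C)(O[Si](CC)(CC)CC)C[C@@H](O[Si](CC)(CC)CC)[C@@H]12
F8 | step 22 | methiodide | C[N+](C)(C)CC1C(=O)O[C@H]2/C=C(/C)[C@H](OCc3ccc(OC)cc3)/C=C\[C@](C)(O[Si](CC)(CC)CC)C[C@@H](O[Si](CC)(CC)CC)[C@@H]12.[I-]
F9 | step 22 | silylated α-methylene lactone | C=C1C(=O)O[C@H]2/C=C(/C)[C@H](OCc3ccc(OC)cc3)/C=C\[C@](C)(O[Si](CC)(CC)CC)C[C@@H](O[Si](CC)(CC)CC)[C@@H]12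
F10 | step 22 | α-methylene lactone diol | C=C1C(=O)O[C@H]2/C=C(/C)[C@H](OCc3ccc(OC)cc3)/C=C\[C@](C)(O)C[C@@H](O)[C@@H]12
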